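**Retrosynthetic overview**

- Feature: the pyran ring O1–C2–C3–C4 of the isoflavan, fused to the A ring at C4a/C8a, is read as an A-ring o-quinone methide (C4=C4a–C8a=O1) plus the C2=C3 unit of a B-ring (E)-enecarbamate with the aryl on C3, the only stereocentre.
- Key disconnection: C3–C4 and O1–C2 by a chiral phosphoric acid-catalysed oxa-[4+2]; the C2 carbamate nitrogen is then replaced by hydrogen and the two phenols are freed.
- Enecarbamate: Curtius rearrangement of the cinnamic acid from the chromene aldehyde, whose 2,2-dimethyl-2H-pyran ring comes from prenal annulation of 3-prenyl-2,4-dihydroxybenzaldehyde.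
- Ring order: B-ring 2H-pyran (step 2), then the chroman pyran ring (step 8); both benzene rings come from 2,4-dihydroxybenzaldehyde.

Key step: step 8

Assumption 1: both phenols are carried as allyl ethers, not silyl ethers. An aryl silyl ether ortho to a formyl group is not expected to survive hot pyridine/piperidine in step 4. The B-ring phenol must also stay masked, because a free ortho-OH would give a coumarin in step 4 and a benzofuran under acid in step 8.

Assumption 2: the sense of induction of the phosphoric acid cannot be predicted with certainty. The route is written for the TRIP enantiomer that gives the (3R) product.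

**Route**

Step 1
Reactants: 1 2,4-dihydroxybenzaldehyde; 2 prenyl bromide
Product: 3 2,4-dihydroxy-3-(3-methylbut-2-enyl)benzaldehyde
Conditions: KOH (2.2 equiv), H2O, 0 °C → rt; chromatography
Reagents that add atoms: none
Why: Direct C-prenylation (C-alkylation of an ambident phenoxide): in water the hydrogen-bonded resorcinolate reacts at carbon, and C3 between the two oxygens is its most electron-rich position, so 3 should be the main C-alkylated product after removal of the 5-prenyl isomer and the O-prenyl ether.

Step 2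
Reactants: 3 2,4-dihydroxy-3-(3-methylbut-2-enyl)benzaldehyde; 4 3-methylbut-2-enal
Product: 6 7-hydroxy-2,2-dimethyl-8-(3-methylbut-2-enyl)-2H-chromene-6-carbaldehyde, via quinone methide dienone 5 (not isolated)
Conditions: EDDA (20 mol%), xylene, 140 °C
Reagents that add atoms: none
Why: Formal [3+3] chromene annulation: Knoevenagel-type condensation of prenal at C5 (the only free nucleophilic ring carbon, since C3 is blocked and the chelated 2-OH has no free ortho position) gives dienone 5, whose oxa-6π electrocyclisation onto the 4-oxygen closes the linear 2,2-dimethyl-2H-pyran ring.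

Step 3
Reactants: 6 7-hydroxy-2,2-dimethyl-8-(3-methylbut-2-enyl)-2H-chromene-6-carbaldehyde
Product: 7 7-(allyloxy)-2,2-dimethyl-8-(3-methylbut-2-enyl)-2H-chromene-6-carbaldehyde
Conditions: allyl bromide, K2CO3, DMF, 50 °C
Reagents that add atoms: allyl bromide, C=CCBr
Why: Williamson O-allylation of the only free phenol; DMF and mild heating overcome the hydrogen bond to the formyl group and the two ortho substituents.

Step 4
Reactants: 7 7-(allyloxy)-2,2-dimethyl-8-(3-methylbut-2-enyl)-2H-chromene-6-carbaldehyde; 8 malonic acid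
Product: 10 (E)-3-[7-(allyloxy)-2,2-dimethyl-8-(3-methylbut-2-enyl)-2H-chromen-6-yl]acrylic acid, via arylidenemalonic acid 9 (not isolated)
Conditions: pyridine, piperidine (cat.), 90 °C
Reagents that add atoms: none
Why: Knoevenagel–Doebner condensation: the aldehyde condenses with malonic acid and diacid 9 loses CO2 in hot pyridine to give the thermodynamically favoured (E)-cinnamic acid; the allyl ether is inert to these conditions.

Step 5
Reactants: 10 (E)-3-[7-(allyloxy)-2,2-dimethyl-8-(3-methylbut-2-enyl)-2H-chromen-6-yl]acrylic acid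
Product: 13 methyl (E)-N-{2-[7-(allyloxy)-2,2-dimethyl-8-(3-methylbut-2-enyl)-2H-chromen-6-yl]vinyl}carbamate, via acyl azide 11 (not isolated), via vinyl isocyanate 12 (not isolated)
Conditions: DPPA, Et3N, toluene, 0 °C → rt, then 85 °C; MeOH, 70 °C; Et3N-deactivated silica
Reagents that add atoms: diphenylphosphoryl azide, [N-]=[N+]=NP(=O)(Oc1ccccc1)Oc1ccccc1; methanol, CO
Why: Curtius rearrangement: acyl azide 11 loses N2 with 1,2-shift of the alkenyl group, which keeps the (E)-geometry, and methanol adds to vinyl isocyanate 12 to give the (E)-enecarbamate.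

Step 6
Reactants: 1 2,4-dihydroxybenzaldehyde
Product: 14 4-(allyloxy)-2-hydroxybenzaldehyde
Conditions: allyl bromide (1.05 equiv), K2CO3 (1.0 equiv), acetone, rt → 50 °C
Reagents that add atoms: allyl bromide, C=CCBr
Why: Williamson alkylation selective for the 4-OH, which is the more acidic phenol (para to the formyl group), while the 2-OH is held in the hydrogen bond to the carbonyl.

Step 7
Reactants: 14 4-(allyloxy)-2-hydroxybenzaldehyde
Product: 15 4-(allyloxy)-2-hydroxybenzyl alcohol
Conditions: NaBH4, THF–MeOH, 0 °C; aq NH4Cl; used fresh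
Reagents that add atoms: none
Why: Borohydride reduction of the aldehyde to the primary benzyl alcohol; the near-neutral work-up avoids premature ionisation of the acid-sensitive 2-hydroxy-4-alkoxybenzyl alcohol.

Step 8
Reactants: 15 4-(allyloxy)-2-hydroxybenzyl alcohol; 13 methyl (E)-N-{2-[7-(allyloxy)-2,2-dimethyl-8-(3-methylbut-2-enyl)-2H-chromen-6-yl]vinyl}carbamate
Product: 17 methyl N-{(2S,3R)-7-(allyloxy)-3-[7-(allyloxy)-2,2-dimethyl-8-(3-methylbut-2-enyl)-2H-chromen-6-yl]chroman-2-yl}carbamate (2,3-trans), via o-quinone methide 16 (not isolated)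
Conditions: TRIP (10 mol%, one antipode), 4 Å MS, CH2Cl2, 0 °C → rt, slow addition of 15 (1.3 equiv)
Reagents that add atoms: none
Why: Proposed new method: the phosphoric acid protonates the benzylic hydroxyl of 15 and water leaves with the push of the ortho-hydroxyl and the para-allyloxy group to give o-quinone methide 16, which stays hydrogen-bonded to the catalyst P–OH while the phosphoryl oxygen binds the N–H of 13; the closest known reaction type is the chiral phosphoric acid-catalysed inverse-demand oxa-Diels–Alder of o-quinone methides from secondary (α-aryl) 2-hydroxybenzyl alcohols with enamides and enecarbamates, and what is new is the unsubstituted methide CH2 from a primary alcohol, with the only lasting stereocentre on the enecarbamate carbon. The aryl-bearing β-carbon of 13 adds to the methide CH2 (C3–C4) and the quinone methide oxygen adds to the N-acyliminium carbon (O1–C2), so the pyran ring closes by an asynchronous concerted [4+2] or, at the stepwise limit, by Michael addition followed by 6-exo-trig O-cyclisation. C3 is set in the C–C bond formation by the catalyst, whose 3,3′-aryl groups shield one face of the doubly hydrogen-bonded enecarbamate; C2 follows from the (E)-alkene, which places N and aryl trans, and is erased in step 9. The step needs regioselectivity (secured by the matched polarity of the nucleophilic β-carbon and the electrophilic CH2), chemoselectivity over the chromene and prenyl alkenes (far less nucleophilic than the enecarbamate, while slow addition of 15 keeps 16 from oligomerising) and face selectivity at C3 (catalyst control, with the catalyst antipode chosen to give 3R).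

Step 9
Reactants: 17 methyl N-{(2S,3R)-7-(allyloxy)-3-[7-(allyloxy)-2,2-dimethyl-8-(3-methylbut-2-enyl)-2H-chromen-6-yl]chroman-2-yl}carbamate
Product: 19 (3R)-7-(allyloxy)-3-[7-(allyloxy)-2,2-dimethyl-8-(3-methylbut-2-enyl)-2H-chromen-6-yl]chroman, via oxocarbenium ion 18 (not isolated)
Conditions: Et3SiH (5 equiv), BF3·OEt2 (2 equiv), CH2Cl2, −78 → −40 °C; aq NaHCO3
Reagents that add atoms: none
Why: Proposed new method: BF3 binds the carbamate carbonyl, which turns the acylamino group into a leaving group and ties up the nitrogen lone pair so that ring opening to an N-acyliminium ion is disfavoured, the ring oxygen expels it to give oxocarbenium ion 18, and Et3SiH reduces C2 to CH2; the closest known reaction types are the BF3/silane reduction of 2-alkoxychromans and chroman-2-ols to chromans and the acid-induced loss of the acylamino group from 2-(acylamino)chromans, and C3 should keep its configuration because excess silane at low temperature captures the cation before C3–H loss.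

Step 10
Reactants: 19 (3R)-7-(allyloxy)-3-[7-(allyloxy)-2,2-dimethyl-8-(3-methylbut-2-enyl)-2H-chromen-6-yl]chroman
Product: 20 (3R)-3-[7-hydroxy-2,2-dimethyl-8-(3-methylbut-2-enyl)-2H-chromen-6-yl]chroman-7-ol (CNP0331403.1)
Conditions: Pd(PPh3)4 (5 mol%), morpholine (10 equiv), THF, rt, degassed
Reagents that add atoms: none
Why: Tsuji–Trost deallylation: Pd(0) ionises both aryl allyl ethers to π-allyl complexes that morpholine intercepts, while the C-prenyl group, the chromene and the C3 stereocentre are untouched under these neutral conditions.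

**Compound list**

1 | 2,4-dihydroxybenzaldehyde | O=Cc1ccc(O)cc1O | starting material
2 | prenyl bromide (1-bromo-3-methylbut-2-ene) | CC(C)=CCBr | starting material
3 | 2,4-dihydroxy-3-(3-methylbut-2-enyl)benzaldehyde | O=Cc1ccc(O)c(CC=C(C)C)c1O | intermediate
4 | 3-methylbut-2-enal (prenal) | CC(C)=CC=O | starting material
5 | 6-hydroxy-5-(3-methylbut-2-enyl)-3-(3-methylbut-2-enylidene)-4-oxocyclohexa-1,5-diene-1-carbaldehyde (quinone methide dienone) | O=CC1=CC(=CC=C(C)C)C(=O)C(CC=C(C)C)=C1O | intermediate (not isolated)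
6 | 7-hydroxy-2,2-dimethyl-8-(3-methylbut-2-enyl)-2H-chromene-6-carbaldehyde | O=Cc1cc2C=CC(C)(C)Oc2c(CC=C(C)C)c1O | intermediate
7 | 7-(allyloxy)-2,2-dimethyl-8-(3-methylbut-2-enyl)-2H-chromene-6-carbaldehyde | O=Cc1cc2C=CC(C)(C)Oc2c(CC=C(C)C)c1OCC=C | intermediate
8 | malonic acid | OC(=O)CC(=O)O | starting material
9 | 2-{[7-(allyloxy)-2,2-dimethyl-8-(3-methylbut-2-enyl)-2H-chromen-6-yl]methylene}malonic acid | OC(=O)C(=Cc1cc2C=CC(C)(C)Oc2c(CC=C(C)C)c1OCC=C)C(=O)O | intermediate (not isolated)
10 | (E)-3-[7-(allyloxy)-2,2-dimethyl-8-(3-methylbut-2-enyl)-2H-chromen-6-yl]acrylic acid | OC(=O)/C=C/c1cc2C=CC(C)(C)Oc2c(CC=C(C)C)c1OCC=C | intermediate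
11 | (E)-3-[7-(allyloxy)-2,2-dimethyl-8-(3-methylbut-2-enyl)-2H-chromen-6-yl]acryloyl azide | [N-]=[N+]=NC(=O)/C=C/c1cc2C=CC(C)(C)Oc2c(CC=C(C)C)c1OCC=C | intermediate (not isolated)
12 | (E)-7-(allyloxy)-6-(2-isocyanatovinyl)-2,2-dimethyl-8-(3-methylbut-2-enyl)-2H-chromene | O=C=N/C=C/c1cc2C=CC(C)(C)Oc2c(CC=C(C)C)c1OCC=C | intermediate (not isolated)
13 | methyl (E)-N-{2-[7-(allyloxy)-2,2-dimethyl-8-(3-methylbut-2-enyl)-2H-chromen-6-yl]vinyl}carbamate | COC(=O)N/C=C/c1cc2C=CC(C)(C)Oc2c(CC=C(C)C)c1OCC=C | intermediate
14 | 4-(allyloxy)-2-hydroxybenzaldehyde | O=Cc1ccc(OCC=C)cc1O | intermediate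
15 | 4-(allyloxy)-2-hydroxybenzyl alcohol | OCc1ccc(OCC=C)cc1O | intermediate
16 | 3-(allyloxy)-6-methylenecyclohexa-2,4-dien-1-one (o-quinone methide) | C=C1C=CC(OCC=C)=CC1=O | intermediate (not isolated)
17 | methyl N-{(2S,3R)-7-(allyloxy)-3-[7-(allyloxy)-2,2-dimethyl-8-(3-methylbut-2-enyl)-2H-chromen-6-yl]chroman-2-yl}carbamate (2,3-trans) | CC(C)=CCc1c(OCC=C)c([C@@H]2[C@@H](NC(=O)OC)Oc3cc(OCC=C)ccc3C2)cc2c1OC(C)(C)C=C2 | intermediate
18 | (3R)-7-(allyloxy)-3-[7-(allyloxy)-2,2-dimethyl-8-(3-methylbut-2-enyl)-2H-chromen-6-yl]-3,4-dihydrochromenylium (oxocarbenium ion) | CC(C)=CCc1c(OCC=C)c([C@@H]2C=[O+]c3cc(OCC=C)ccc3C2)cc2c1OC(C)(C)C=C2 | intermediate (not isolated)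
19 | (3R)-7-(allyloxy)-3-[7-(allyloxy)-2,2-dimethyl-8-(3-methylbut-2-enyl)-2H-chromen-6-yl]chroman | CC(C)=CCc1c(OCC=C)c([C@@H]2COc3cc(OCC=C)ccc3C2)cc2c1OC(C)(C)C=C2 | intermediate
20 | (3R)-3-[7-hydroxy-2,2-dimethyl-8-(3-methylbut-2-enyl)-2H-chromen-6-yl]chroman-7-ol (CNP0331403.1) | CC(C)=CCc1c(O)c([C@@H]2COc3cc(O)ccc3C2)cc2c1OC(C)(C)C=C2 | target

**Step count**

Total steps: 10. Longest linear sequence: 8 (steps 1–5, 8, 9, 10).

**Steps most likely to fail**

Step 8 (Proposed new method). The primary benzyl alcohol may fail to ionise under the weak acid. The quinone methide may be consumed by Friedel–Crafts oligomerisation with the electron-rich arenes present. The catalyst may also discriminate poorly between the faces of the enecarbamate.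

The fallback is an auxiliary-controlled alkylation (Evans alkylation, known chemistry). It sets out from 13 and 14 and returns to the route at 19.
- 13 is hydrolysed with aqueous oxalic acid in THF to the arylacetaldehyde F1.
- F1 is oxidised (NaClO2, NaH2PO4, 2-methylbut-2-ene, t-BuOH–H2O) to the arylacetic acid F2.
- F2 is coupled through its pivalic mixed anhydride with lithiated (R)-4-benzyloxazolidin-2-one to the N-acyl oxazolidinone F3.
- In parallel, 14 is silylated (TBSCl, imidazole, DMF) to the silyl ether F4, reduced (NaBH4, EtOH, 0 °C, short time) to the benzyl alcohol F5 and converted (CBr4, PPh3) into the benzyl bromide F6.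
- The sodium enolate of F3 (NaHMDS, THF, −78 °C) is alkylated by F6 on the face away from the benzyl group. This gives the alkylated imide F7, with the (R)-configured carbon that becomes C3.
- LiBH4 removes the auxiliary to give the primary alcohol F8, and TBAF frees the phenol to give the phenol-alcohol F9.
- Mitsunobu etherification (PPh3, DIAD, THF) closes the pyran ring to 19.

Step 9 (Proposed new method). Ionisation on the other side, with loss of the ring phenoxide, would give an open N-acyliminium ion and, after hydride transfer, a ring-opened carbamate. The cation may also be caught by the neighbouring B-ring ether oxygen, or lose the C3 proton, which would erode the stereocentre. The chromene double bond may be reduced if protic acid builds up.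

The fallback uses known chemistry, sets out from 17 and returns at 19.
- Mild aqueous acid hydrolysis (oxalic acid, THF–H2O, rt) gives the lactol F10. This leads to the same product whichever C–heteroatom bond ionises.
- NaBH4 (EtOH, 0 °C) reduces the open hydroxy-aldehyde form to the phenol-alcohol F9, the same compound as in the fallback to step 8.
- Mitsunobu ring closure (PPh3, DIAD) gives 19.
- Hydrolysis and reduction are run without delay to limit epimerisation of the α-aryl aldehyde.

Step 1. O-prenylation, prenylation at C5 and double prenylation compete with attack at C3, so a modest yield and a tedious separation are expected.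

The fallback sets out from 1 and returns at 3.
- Selective 4-O-alkylation with 3-chloro-3-methylbut-1-yne (K2CO3, KI, cat. CuI, acetone) gives the propargyl ether F11.
- Lindlar semi-hydrogenation (H2, Lindlar catalyst, quinoline, EtOAc) gives the 1,1-dimethylallyl ether F12.
- A thermal aromatic Claisen rearrangement (N,N-diethylaniline, 130 °C) delivers 3. It should go to C3 because the chelated ortho-hydroxy aldehyde fixes the C3=C4 double bond.

**Further compounds**

F1 | step 8 | 2-[7-(allyloxy)-2,2-dimethyl-8-(3-methylbut-2-enyl)-2H-chromen-6-yl]acetaldehyde | O=CCc1cc2C=CC(C)(C)Oc2c(CC=C(C)C)c1OCC=C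
F2 | step 8 | 2-[7-(allyloxy)-2,2-dimethyl-8-(3-methylbut-2-enyl)-2H-chromen-6-yl]acetic acid | OC(=O)Cc1cc2C=CC(C)(C)Oc2c(CC=C(C)C)c1OCC=C
F3 | step 8 | (4R)-4-benzyl-3-{2-[7-(allyloxy)-2,2-dimethyl-8-(3-methylbut-2-enyl)-2H-chromen-6-yl]acetyl}oxazolidin-2-one | O=C(Cc1cc2C=CC(C)(C)Oc2c(CC=C(C)C)c1OCC=C)N1[C@H](Cc2ccccc2)COC1=O
F4 | step 8 | 4-(allyloxy)-2-(tert-butyldimethylsilyloxy)benzaldehyde | O=Cc1ccc(OCC=C)cc1O[Si](C)(C)C(C)(C)C
F5 | step 8 | [4-(allyloxy)-2-(tert-butyldimethylsilyloxy)phenyl]methanol | OCc1ccc(OCC=C)cc1O[Si](C)(C)C(C)(C)C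
F6 | step 8 | [5-(allyloxy)-2-(bromomethyl)phenoxy](tert-butyl)dimethylsilane | BrCc1ccc(OCC=C)cc1O[Si](C)(C)C(C)(C)C
F7 | step 8 | (4R)-4-benzyl-3-{(2R)-3-[4-(allyloxy)-2-(tert-butyldimethylsilyloxy)phenyl]-2-[7-(allyloxy)-2,2-dimethyl-8-(3-methylbut-2-enyl)-2H-chromen-6-yl]propanoyl}oxazolidin-2-one | CC(C)=CCc1c(OCC=C)c([C@@H](Cc3ccc(OCC=C)cc3O[Si](C)(C)C(C)(C)C)C(=O)N3[C@H](Cc4ccccc4)COC3=O)cc2c1OC(C)(C)C=C2
F8 | step 8 | (2R)-3-[4-(allyloxy)-2-(tert-butyldimethylsilyloxy)phenyl]-2-[7-(allyloxy)-2,2-dimethyl-8-(3-methylbut-2-enyl)-2H-chromen-6-yl]propan-1-ol | CC(C)=CCc1c(OCC=C)c([C@@H](Cc3ccc(OCC=C)cc3O[Si](C)(C)C(C)(C)C)CO)cc2c1OC(C)(C)C=C2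
F9 | step 8 | 5-(allyloxy)-2-{(2R)-2-[7-(allyloxy)-2,2-dimethyl-8-(3-methylbut-2-enyl)-2H-chromen-6-yl]-3-hydroxypropyl}phenol | CC(C)=CCc1c(OCC=C)c([C@@H](Cc3ccc(OCC=C)cc3O)CO)cc2c1OC(C)(C)C=C2
F10 | step 9 | (3R)-7-(allyloxy)-3-[7-(allyloxy)-2,2-dimethyl-8-(3-methylbut-2-enyl)-2H-chromen-6-yl]chroman-2-ol (mixture of C2 epimers) | CC(C)=CCc1c(OCC=C)c([C@@H]2C(O)Oc3cc(OCC=C)ccc3C2)cc2c1OC(C)(C)C=C2
F11 | step 1 | 2-hydroxy-4-[(2-methylbut-3-yn-2-yl)oxy]benzaldehyde | O=Cc1ccc(OC(C)(C)C#C)cc1O
F12 | step 1 | 2-hydroxy-4-[(2-methylbut-3-en-2-yl)oxy]benzaldehyde | O=Cc1ccc(OC(C)(C)C=C)cc1O
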